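## Retrosynthetic overview

1. The target comes from a triol by one double isobutyrylation of its two primary hydroxyls. The triol comes from a 2-(hydroxymethyl)-5-(penta-1,4-dien-2-yl)cyclohexenone and (R)-2-methylbut-3-ene-1,2-diol by E-selective cross-metathesis.
2. The hydroxymethyl group comes from a Morita–Baylis–Hillman reaction of (R)-5-(penta-1,4-dien-2-yl)cyclohex-2-enone with formaldehyde.
3. That enone comes from (R)-5-silyloxycyclohex-2-enone, used as a chiral cyclohexa-2,5-dienone equivalent, by anti conjugate addition of a 2-metallo-penta-1,4-diene and β-elimination.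
4. Key step: the (R)-silyloxy-enone comes from meso cis-3,5-bis(silyloxy)cyclohexanone by enantiotopic-proton-selective deprotonation/E1cB with a chiral lithium amide. The meso ketone comes from phloroglucinol by all-cis hydrogenation, bis-silylation and oxidation.
5. Ring order: the only ring is the phloroglucinol carbocycle, carried through intact; no ring is formed.

Assumption: the (S,S)-enantiomer of the lithium amide is taken to remove the α-proton that leads to (R)-6; if a test run shows the opposite sense, the (R,R)-amide is used with no other change.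

## Route

Step 1
Reactants: 1 phloroglucinol (benzene-1,3,5-triol)
Product: 2 all-cis-cyclohexane-1,3,5-triol
Conditions: H2 (70 bar), 5% Rh/Al2O3, EtOH–H2O, 60 °C; recrystallise
Reagents that add atoms: none
Why: Heterogeneous arene hydrogenation adds all hydrogens from the catalyst-bound face, so the three C–O bonds end up all-cis (meso triol, crystallises from the minor isomers); this is where the aromatic ring is broken.

Step 2
Reactants: 2 all-cis-cyclohexane-1,3,5-triol
Product: 3 all-cis-3,5-bis[(tert-butyldimethylsilyl)oxy]cyclohexan-1-ol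
Conditions: TBSCl (2.0 equiv), imidazole, DMF, 0 °C to rt; mono- and tris-ethers recycled
Reagents that add atoms: tert-butyldimethylsilyl chloride, CC(C)(C)[Si](C)(C)Cl
Why: Silyl ether formation on a triol with three equivalent equatorial hydroxyls is statistical (about half bis-ether) and does not touch the stereocentres.

Step 3
Reactants: 3 all-cis-3,5-bis[(tert-butyldimethylsilyl)oxy]cyclohexan-1-ol
Product: 4 cis-3,5-bis[(tert-butyldimethylsilyl)oxy]cyclohexan-1-one (meso)
Conditions: TPAP (5 mol%), NMO, 4 Å MS, CH2Cl2, rt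
Reagents that add atoms: none
Why: Ley–Griffith oxidation is neutral and non-aqueous, so the β,β′-bis(silyloxy) ketone forms without β-elimination and stays meso.

Step 4 (key step)
Reactants: 4 cis-3,5-bis[(tert-butyldimethylsilyl)oxy]cyclohexan-1-one
Product: 6 (5R)-5-[(tert-butyldimethylsilyl)oxy]cyclohex-2-en-1-one, via lithium enolate 5 (not isolated)
Conditions: (S,S)-bis(1-phenylethyl)amine, n-BuLi (1.05 equiv), LiCl, THF, −78 °C, 4 added slowly; then −78 to −20 °C; H2O quench
Reagents that add atoms: none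
Why: Enantioselective deprotonation of a meso ketone by a chiral lithium amide, then E1cB loss of the β-silyloxide on warming: the amide removes a proton from one of the two enantiotopic α-CH2 groups (the one next to the S-configured C–O carbon), that silyloxy group leaves, and the untouched C–OTBS carbon becomes the (R) stereocentre of 6.

Step 5
Reactants: 7 2,3-dibromoprop-1-ene
Product: 8 2-bromopenta-1,4-diene
Conditions: CH2=CHMgBr, CuI (5 mol%), THF, −20 to 0 °C
Reagents that add atoms: vinylmagnesium bromide, C=C[Mg]Br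
Why: Copper-catalysed allylic substitution of the allylic bromide by the vinyl Grignard reagent (SN2 and SN2′ give the same product) leaves the less reactive vinylic bromide in place.

Step 6
Reactants: 6 (5R)-5-[(tert-butyldimethylsilyl)oxy]cyclohex-2-en-1-one; 8 2-bromopenta-1,4-diene
Product: 12 (5R)-5-(penta-1,4-dien-2-yl)cyclohex-2-en-1-one, via Grignard reagent 9 (not isolated), via silyl enol ether 10 (not isolated), via trans ketone 11 (not isolated)
Conditions: 8, Mg, THF, 35 °C; CuBr·SMe2 (10 mol%), TMSCl, 6, THF, −78 °C; 1 M HCl, 0 °C; crude, DBU, CH2Cl2, rt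
Reagents that add atoms: none
Why: Copper-catalysed conjugate addition of the alkenyl Grignard reagent occurs anti to the C5 silyloxy group (axial attack on the half-chair, trans adduct), and DBU then expels that silyloxy group by E1cB on the other side of the carbonyl, so the new C–C stereocentre becomes C5 (R) of 12.

Step 7
Reactants: 12 (5R)-5-(penta-1,4-dien-2-yl)cyclohex-2-en-1-one
Product: 13 (5R)-2-(hydroxymethyl)-5-(penta-1,4-dien-2-yl)cyclohex-2-en-1-one
Conditions: 37% aq. HCHO, DMAP (20 mol%), THF, rt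
Reagents that add atoms: formaldehyde, C=O
Why: Morita–Baylis–Hillman reaction: DMAP adds to the enone, the enolate hydroxymethylates at C2 and DMAP is expelled, which restores the C2=C3 double bond without touching C5.

Step 8
Reactants: 14 (S)-2-methylglycidol, [(2S)-2-methyloxiran-2-yl]methanol
Product: 15 (2R)-2-methylbut-3-ene-1,2-diol
Conditions: Me3S+ I− (4 equiv), n-BuLi (3.9 equiv), THF, −10 °C to rt
Reagents that add atoms: trimethylsulfonium iodide, C[S+](C)C.[I-]
Why: Epoxide-to-allylic-alcohol one-carbon homologation with dimethylsulfonium methylide (the ylide opens the epoxide CH2, then base-induced α′,β-elimination of dimethyl sulfide); the quaternary carbon is not involved, so its configuration is kept and (S) becomes (R) only through the change in CIP priorities.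

Step 9
Reactants: 13 (5R)-2-(hydroxymethyl)-5-(penta-1,4-dien-2-yl)cyclohex-2-en-1-one; 15 (2R)-2-methylbut-3-ene-1,2-diol (3 equiv)
Product: 16 (5R)-5-[(4E,6R)-6,7-dihydroxy-6-methylhepta-1,4-dien-2-yl]-2-(hydroxymethyl)cyclohex-2-en-1-one
Conditions: Hoveyda–Grubbs II (5 mol%), 1,4-benzoquinone (10 mol%), CH2Cl2, 40 °C
Reagents that add atoms: none
Why: Olefin cross-metathesis between the unhindered allyl terminus of 13 and the tertiary allylic alcohol olefin of 15 (slow to homodimerise) gives the E-alkene for steric reasons; the 1,1-disubstituted alkene and the enone are inert and benzoquinone suppresses migration of the skipped diene.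

Step 10
Reactants: 16 (5R)-5-[(4E,6R)-6,7-dihydroxy-6-methylhepta-1,4-dien-2-yl]-2-(hydroxymethyl)cyclohex-2-en-1-one
Product: 17 target, (2R,3E)-2-hydroxy-2-methyl-6-[(1R)-4-{[(2-methylpropanoyl)oxy]methyl}-3-oxocyclohex-4-en-1-yl]hepta-3,6-dien-1-yl 2-methylpropanoate
Conditions: (i-PrCO)2O (2.3 equiv), Et3N, DMAP (5 mol%), CH2Cl2, −20 to 0 °C
Reagents that add atoms: isobutyric anhydride, CC(C)C(=O)OC(=O)C(C)C
Why: Chemoselective DMAP-catalysed esterification of the two primary hydroxyls; the tertiary allylic hydroxyl is too hindered for the branched anhydride at low temperature and no stereocentre is touched.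

## Compound list

1 | phloroglucinol (benzene-1,3,5-triol) | Oc1cc(O)cc(O)c1 | starting material
2 | all-cis-cyclohexane-1,3,5-triol (meso) | O[C@H]1C[C@@H](O)C[C@@H](O)C1 | intermediate
3 | all-cis-3,5-bis[(tert-butyldimethylsilyl)oxy]cyclohexan-1-ol (meso) | O[C@H]1C[C@@H](O[Si](C)(C)C(C)(C)C)C[C@@H](O[Si](C)(C)C(C)(C)C)C1 | intermediate
4 | cis-(3R,5S)-3,5-bis[(tert-butyldimethylsilyl)oxy]cyclohexan-1-one (meso) | O=C1C[C@@H](O[Si](C)(C)C(C)(C)C)C[C@@H](O[Si](C)(C)C(C)(C)C)C1 | intermediate
5 | lithium (3S,5R)-3,5-bis[(tert-butyldimethylsilyl)oxy]cyclohex-1-en-1-olate | [Li]OC1=C[C@@H](O[Si](C)(C)C(C)(C)C)C[C@@H](O[Si](C)(C)C(C)(C)C)C1 | intermediate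
6 | (5R)-5-[(tert-butyldimethylsilyl)oxy]cyclohex-2-en-1-one | O=C1C=CC[C@@H](O[Si](C)(C)C(C)(C)C)C1 | intermediate
7 | 2,3-dibromoprop-1-ene | C=C(Br)CBr | starting material
8 | 2-bromopenta-1,4-diene | C=C(Br)CC=C | intermediate
9 | (penta-1,4-dien-2-yl)magnesium bromide | C=C([Mg]Br)CC=C | intermediate
10 | trimethylsilyl enol ether of 11 (C1=C2 enol ether, 3R,5R, 3,5-trans) | C[Si](C)(C)OC1=C[C@H](C(=C)CC=C)C[C@@H](O[Si](C)(C)C(C)(C)C)C1 | intermediate
11 | trans-(3R,5R)-3-[(tert-butyldimethylsilyl)oxy]-5-(penta-1,4-dien-2-yl)cyclohexan-1-one | O=C1C[C@H](C(=C)CC=C)C[C@@H](O[Si](C)(C)C(C)(C)C)C1 | intermediate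
12 | (5R)-5-(penta-1,4-dien-2-yl)cyclohex-2-en-1-one | C=CCC(=C)[C@@H]1CC=CC(=O)C1 | intermediate
13 | (5R)-2-(hydroxymethyl)-5-(penta-1,4-dien-2-yl)cyclohex-2-en-1-one | C=CCC(=C)[C@@H]1CC=C(CO)C(=O)C1 | intermediate
14 | (S)-2-methylglycidol, [(2S)-2-methyloxiran-2-yl]methanol | C[C@]1(CO)CO1 | starting material
15 | (2R)-2-methylbut-3-ene-1,2-diol | C=C[C@@](C)(O)CO | intermediate
16 | (5R)-5-[(4E,6R)-6,7-dihydroxy-6-methylhepta-1,4-dien-2-yl]-2-(hydroxymethyl)cyclohex-2-en-1-one | C=C(C/C=C/[C@@](C)(O)CO)[C@@H]1CC=C(CO)C(=O)C1 | intermediate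
17 | (2R,3E)-2-hydroxy-2-methyl-6-[(1R)-4-{[(2-methylpropanoyl)oxy]methyl}-3-oxocyclohex-4-en-1-yl]hepta-3,6-dien-1-yl 2-methylpropanoate | C=C(C/C=C/[C@@](C)(O)COC(=O)C(C)C)[C@@H]1CC=C(COC(=O)C(C)C)C(=O)C1 | target

## Step count and risks

Total steps: 10. Longest linear sequence: 8 (steps 1, 2, 3, 4, 6, 7, 9, 10).

Step 4 is the most likely to fail. The ee and the sense of induction are not secured for this substrate, and excess base can push 6 on to phenol by a second elimination. The fallback is an enzymatic desymmetrisation that sets out from 2 and comes back at 6. Triol 2 is mono-silylated (TBSCl 1.0 equiv, imidazole) to the meso diol all-cis-5-[(tert-butyldimethylsilyl)oxy]cyclohexane-1,3-diol F1. A lipase chosen by screening (Pseudomonas cepacia lipase or CAL-B, vinyl acetate, MTBE) acetylates one enantiotopic hydroxyl to give (1R,3S,5S)-3-hydroxy-5-[(tert-butyldimethylsilyl)oxy]cyclohexyl acetate F2. TPAP/NMO oxidises the free hydroxyl to (3S,5R)-3-acetoxy-5-[(tert-butyldimethylsilyl)oxy]cyclohexan-1-one F3, and DBU eliminates acetic acid to give 6.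

Step 6 is second. The 2-metallo-1,4-diene has an acidic bis-allylic CH2 and may not form or add cleanly. The fallback sets out from 6 and comes back at 12, building the allyl branch after the ring stereocentre is set. Commercial isopropenylmagnesium bromide (CuBr·SMe2 cat., THF, −78 °C, aqueous work-up) adds to 6 to give trans-(3R,5R)-3-[(tert-butyldimethylsilyl)oxy]-5-(prop-1-en-2-yl)cyclohexan-1-one F4. DBU gives (5R)-5-(prop-1-en-2-yl)cyclohex-2-en-1-one F5. Ene-type allylic chlorination (Ca(OCl)2, solid CO2, CH2Cl2–H2O, 0 °C) gives (5R)-5-(3-chloroprop-1-en-2-yl)cyclohex-2-en-1-one F6. Stille coupling of F6 with tributyl(vinyl)stannane (Pd2(dba)3, tri-2-furylphosphine, THF, 50 °C) gives 12.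

Step 8 is third. The ylide has to open a 2,2-disubstituted epoxide that carries a free alkoxide, and the small diol is water-soluble. The fallback sets out from 14 and comes back at 15 by a selenoxide route. (Phenylselanyl)methyllithium (from bis(phenylselanyl)methane and n-BuLi, THF, −78 °C) opens the epoxide CH2 of 14 to give (2R)-2-methyl-4-(phenylselanyl)butane-1,2-diol F7. H2O2 (THF, 0 °C to rt) oxidises it to (2R)-2-methyl-4-(phenylseleninyl)butane-1,2-diol F8, which undergoes syn-elimination at room temperature to give 15.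

## Further compounds

F1 | step 4 | all-cis-5-[(tert-butyldimethylsilyl)oxy]cyclohexane-1,3-diol (meso) | O[C@H]1C[C@@H](O)C[C@@H](O[Si](C)(C)C(C)(C)C)C1
F2 | step 4 | (1R,3S,5S)-3-hydroxy-5-[(tert-butyldimethylsilyl)oxy]cyclohexyl acetate (all-cis) | O[C@H]1C[C@@H](OC(C)=O)C[C@@H](O[Si](C)(C)C(C)(C)C)C1
F3 | step 4 | (3S,5R)-3-acetoxy-5-[(tert-butyldimethylsilyl)oxy]cyclohexan-1-one | O=C1C[C@@H](OC(C)=O)C[C@@H](O[Si](C)(C)C(C)(C)C)C1
F4 | step 6 | trans-(3R,5R)-3-[(tert-butyldimethylsilyl)oxy]-5-(prop-1-en-2-yl)cyclohexan-1-one | O=C1C[C@H](C(C)=C)C[C@@H](O[Si](C)(C)C(C)(C)C)C1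
F5 | step 6 | (5R)-5-(prop-1-en-2-yl)cyclohex-2-en-1-one | C=C(C)[C@@H]1CC=CC(=O)C1
F6 | step 6 | (5R)-5-(3-chloroprop-1-en-2-yl)cyclohex-2-en-1-one | C=C(CCl)[C@@H]1CC=CC(=O)C1
F7 | step 8 | (2R)-2-methyl-4-(phenylselanyl)butane-1,2-diol | C[C@](O)(CO)CC[Se]c1ccccc1
F8 | step 8 | (2R)-2-methyl-4-(phenylseleninyl)butane-1,2-diol | C[C@](O)(CO)CC[Se](=O)c1ccccc1
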